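Count the half-lives before you trust a yield read from this flask.

    G ⇌ E (K1 = 0.031, k1 = 0.0936 s⁻¹)
    D + E ⇌ D.E (K2 = 270 M⁻¹, k2 = 58.8 M⁻¹ s⁻¹)
    D.E ⇌ Q (K3 = 0.965, k3 = 0.147 s⁻¹)

G 0.0010 M (in portions, 2); D 5.00 equiv; time 12 min; the portions of G follow each other after 8.0 s, the first at the start

- D.E at 12 min, in percent of the G charged
- Q at 12 min, in percent of the G charged

I begin with E, the way through which G reaches D.E. G and E relax into each other with a half-life of 0.223 s, shorter than the 8.0 s between the portions, so in this flask E keeps pace with G, and it holds 3.01 % of their sum. D takes up E with 58.8 M⁻¹ s⁻¹ times its concentration, so the feed from G into D.E has the constant 0.00884 s⁻¹. The half-life that belongs to this constant, with D as charged and nothing returning, I call the feed half-life t_f: 78.4 s. The return of D.E runs with 0.218 s⁻¹, larger than the feed constant, and in this flask I expect that return to quicken the approach to balance, so I take t_f as a long estimate.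

Now I set this flask beside the same flask read at 30 min. The second portion comes at 8.0 s, shorter than t_f, so I count from the start: 9.18 feed half-lives in this flask and 23.0 in the later reading. By this count this flask has about 0.172 % of its way to balance still to go, because its time is longer than t_f, and I expect both readings to stand at the same balance, which is thermodynamic control.

The balance is short work. D.E stands to G as w, the product of the first two equilibrium constants and [D]. With D as charged, w is 0.0418, and D.E plus Q hold 7.39 % of the G charged. That lowers D to 0.00493 M, so w becomes 0.0412, and I commit to 3.71 % of D.E and 3.58 % of Q. The forecast reads 3.71 % and 3.58 %, on the ground that “the flask is at full equilibrium”.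

This flask gives 3.71 % of D.E and 3.58 % of Q, which checks my balance. Its step from D.E to Q relaxes with a half-life of 2.32 s, shorter than the 12 min of the run, and the backward turnover of that step stands at 99.1 % of the forward one. The count carries over: 9.18 feed half-lives of 78.4 s lie behind this flask and 23.0 behind the same flask read at 30 min, which holds 3.71 % of D.E and 3.58 % of Q.

The constants were set for the occasion.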